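**Plan**

- Cuts, in retrosynthetic order: the C11–O aryl ether bond (Mitsunobu with isofraxidin), the C9–C11 bond ([2,3]-shift from an oxygen on C7), the C3–C4 bond of ring A (radical closure), then the C10–C1 and C10–CH3 bonds (two enolate alkylations).
- Enabling feature: ring B (C5–C10), with the C5 stereocentre, the C8 methyl and the C7=C8 alkene, is the six-membered ring of (R)-carvone. The isopropenyl carbon is C4 and already holds one of the geminal methyls, and the α′ carbon is C10. With a C1–C3 aldehyde chain on C10, ring A lacks only the C3–C4 bond to a quaternary carbon.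
- Forward order: ring B is bought; C10 is made quaternary (methyl, then allyl); the allyl group becomes the C3 aldehyde; ring A closes by hydrogen-atom transfer to the isopropenyl group and 6-exo addition of the C4 radical to C3. The enone is then converted into the 7α-allylic alcohol, whose oxygen carries C11 onto C9, and the coumarin is attached last.
- Stereochemistry: C5 comes from (R)-carvone; C10 from allylation anti to the isopropenyl group; C7–O from enone epoxidation on the α face; C9 from suprafacial transfer of CH2 from the 7α oxygen. The C3 carbinol centre is transient.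

Key step: step 5

Remark: drimane numbering is used (C11 is the CH2O carbon; α is the face of H-5, β the face of the C10 methyl); 4 is carried on as its C6 epimer mixture; isofraxidin and tributyl(iodomethyl)stannane are taken as purchased.

**Route**

Step 1
Reactants: 1 (R)-carvone; 2 iodomethane
Product: 4 trans-6-methylcarvone, via lithium dienolate of carvone 3 (not isolated)
Conditions: LiN(i-Pr)2, THF, −78 °C; then MeI, −78 → 0 °C
Reagents that add atoms: iodomethane, CI
Why: Enolate alkylation: kinetic α′ deprotonation gives the cross-conjugated dienolate, which is C-methylated, and the new C6 centre need not be controlled because it is enolized again in step 2.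

Step 2
Reactants: 4 trans-6-methylcarvone; 5 allyl bromide
Product: 7 6-allyl-6-methylcarvone (allyl trans to isopropenyl), via lithium enolate of 6-methylcarvone 6 (not isolated)
Conditions: LiN(i-Pr)2, THF, −78 °C; then allyl bromide, DMPU, −78 °C → rt
Reagents that add atoms: allyl bromide, C=CCBr
Why: Enolate alkylation: allyl bromide attacks the tetrasubstituted enolate on the face anti to the neighbouring isopropenyl group, which sets the quaternary carbon (C10 of the target) with allyl trans and methyl cis to that group.

Step 3
Reactants: 7 6-allyl-6-methylcarvone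
Product: 9 6-(3-hydroxypropyl)-6-methylcarvone (hydroxypropyl trans to isopropenyl), via B-alkyldicyclohexylborane 8 (not isolated)
Conditions: Cy2BH (from BH3·SMe2 and cyclohexene), THF, 0 °C; then NaBO3·4H2O, H2O, rt
Reagents that add atoms: sodium perborate (NaBO3·4H2O), [Na+].[Na+].O[B-]1(O)OO[B-](O)(O)OO1
Why: Hydroboration–oxidation: the hindered dialkylborane should add anti-Markovnikov to the monosubstituted allyl alkene faster than to the 1,1-disubstituted isopropenyl group or the electron-poor enone, perborate oxidizes the C–B bond without the strongly alkaline peroxide that would epoxidize the enone, and any allylic carbinol from partial ketone reduction is returned to the enone in step 4.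

Step 4
Reactants: 9 6-(3-hydroxypropyl)-6-methylcarvone
Product: 10 6-methyl-6-(3-oxopropyl)carvone (oxopropyl trans to isopropenyl)
Conditions: Dess–Martin periodinane, NaHCO3, CH2Cl2, 0 °C → rt
Reagents that add atoms: none
Why: Dess–Martin oxidation converts the primary alcohol into the aldehyde under buffered conditions that leave the enone and the isopropenyl group untouched.

Step 5
Reactants: 10 6-methyl-6-(3-oxopropyl)carvone
Product: 11 3β-hydroxy-11-nordrim-7-en-9-one (5α-H, 10β-CH3)
Conditions: Fe(acac)3 (cat.), PhSiH3, EtOH/(CH2OH)2, 60 °C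
Reagents that add atoms: none
Why: PhSiH3 converts Fe(acac)3 (trivalent iron) in ethanol into an iron hydride that passes a hydrogen atom to the CH2 terminus of the isopropenyl group, so the tertiary C4 radical forms with both methyl groups in place (Markovnikov metal-hydride hydrogen-atom transfer). The radical adds to the aldehyde carbon C3 and closes ring A in the 6-exo-trig mode through a chair, forming the C3–C4 bond, and the alkoxy radical is reduced by divalent iron and protonated by the solvent; the closest known reaction type is the iron-hydride-initiated reductive radical cyclization of alkenes onto ketones and aldehydes. C3 is the only new stereocentre: the aldehyde oxygen should lie equatorial in the chair and give the 3β carbinol, but this centre is oxidized in step 13, so an epimer would converge. The trans ring fusion is not decided here, since C5 and C10 are already fixed by carvone and by step 2. The step needs hydrogen-atom transfer to the isopropenyl group and not to the enone; the electron-poor, trisubstituted enone alkene should accept the hydrogen atom more slowly, and the C4 radical could reach C7 or C9 only through a four-membered ring, so the aldehyde is its only intramolecular partner.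

Step 6
Reactants: 11 3β-hydroxy-11-nordrim-7-en-9-one
Product: 12 3β-(tert-butyldimethylsilyloxy)-11-nordrim-7-en-9-one
Conditions: TBSOTf, 2,6-lutidine, CH2Cl2, −78 → 0 °C
Reagents that add atoms: tert-butyldimethylsilyl triflate, CC(C)(C)[Si](C)(C)OS(=O)(=O)C(F)(F)F
Why: Silyl ether formation: the silyl triflate silylates the hindered equatorial carbinol next to the geminal methyls at low temperature and masks C3 against the base, hydrazine and organolithium steps that follow.

Step 7
Reactants: 12 3β-(tert-butyldimethylsilyloxy)-11-nordrim-7-en-9-one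
Product: 13 3β-(tert-butyldimethylsilyloxy)-7α,8α-epoxy-11-nordriman-9-one
Conditions: H2O2 (30% aq.), NaOH, MeOH, 0 °C
Reagents that add atoms: hydrogen peroxide, OO
Why: Weitz–Scheffer nucleophilic epoxidation: hydroperoxide should add to C7 axially on the α face, trans to the C5–C4 bond as in the epoxidation of carvone itself, and the enolate closes to the 7α,8α-epoxide, which sets the C7 oxygen configuration used in step 10.

Step 8
Reactants: 13 3β-(tert-butyldimethylsilyloxy)-7α,8α-epoxy-11-nordriman-9-one
Product: 15 3β-(tert-butyldimethylsilyloxy)-11-nordrim-8-en-7α-ol, via epoxy hydrazone 14 (not isolated)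
Conditions: N2H4·H2O, AcOH, MeOH, 0 °C → rt
Reagents that add atoms: none
Why: Wharton transposition: the epoxy hydrazone opens to a vinyl diazene that loses dinitrogen, which leaves the C8=C9 alkene and an unbroken C7–O bond, so the 7α configuration is retained.

Step 9
Reactants: 15 3β-(tert-butyldimethylsilyloxy)-11-nordrim-8-en-7α-ol; 16 tributyl(iodomethyl)stannane
Product: 18 3β-(tert-butyldimethylsilyloxy)-7α-[(tributylstannyl)methoxy]-11-nordrim-8-ene, via potassium 7α-alkoxide 17 (not isolated)
Conditions: KH, THF, 0 °C; then ICH2SnBu3, 0 °C → rt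
Reagents that add atoms: tributyl(iodomethyl)stannane, IC[Sn](CCCC)(CCCC)CCCC
Why: Williamson etherification of the potassium alkoxide with the reactive iodomethylstannane gives the stannylmethyl ether without touching the silyl ether.

Step 10
Reactants: 18 3β-(tert-butyldimethylsilyloxy)-7α-[(tributylstannyl)methoxy]-11-nordrim-8-ene
Product: 20 3β-(tert-butyldimethylsilyloxy)-9-epi-drim-7-en-11-ol (9β-H), via α-alkoxymethyllithium 19 (not isolated)
Conditions: n-BuLi, THF, −78 → −20 °C; then aq. NH4Cl
Reagents that add atoms: none
Why: Still–Wittig [2,3]-sigmatropic rearrangement: tin–lithium exchange gives the α-alkoxymethyllithium, whose carbon is delivered suprafacially from the pseudoaxial 7α oxygen to the α face of C9, anti to the C10 methyl, which sets C9 (9β-H, α-CH2OH) and moves the alkene to C7=C8.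

Step 11
Reactants: 20 3β-(tert-butyldimethylsilyloxy)-9-epi-drim-7-en-11-ol; 21 isofraxidin
Product: 22 7-O-[3β-(tert-butyldimethylsilyloxy)-9-epi-drim-7-en-11-yl]isofraxidin
Conditions: PPh3, DIAD, THF, 0 °C → rt
Reagents that add atoms: isofraxidin, COc1cc2ccc(=O)oc2c(OC)c1O
Why: Mitsunobu etherification: the primary alcohol is activated as its oxyphosphonium salt and displaced at C11, which is not a stereocentre, by the acidic phenol of isofraxidin under neutral conditions that should avoid elimination toward the diene.

Step 12
Reactants: 22 7-O-[3β-(tert-butyldimethylsilyloxy)-9-epi-drim-7-en-11-yl]isofraxidin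
Product: 23 7-O-(3β-hydroxy-9-epi-drim-7-en-11-yl)isofraxidin
Conditions: HF (48% aq.), MeCN, rt
Reagents that add atoms: none
Why: Fluoride-driven desilylation frees the C3 carbinol, and the coumarin lactone, the aryl alkyl ether and the trisubstituted alkene should tolerate aqueous HF in acetonitrile.

Step 13
Reactants: 23 7-O-(3β-hydroxy-9-epi-drim-7-en-11-yl)isofraxidin
Product: 24 7-O-(3-oxo-9-epi-drim-7-en-11-yl)isofraxidin (CNP0127079.1)
Conditions: Dess–Martin periodinane, NaHCO3, CH2Cl2, rt
Reagents that add atoms: none
Why: Dess–Martin oxidation of the secondary carbinol gives the C3 ketone and removes the transient C3 stereocentre, and no stereocentre is α to the new carbonyl (C2 is CH2, C4 is quaternary), so none can epimerize.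

**Compound list**

1 | (R)-carvone | CC1=CC[C@@H](C(C)=C)CC1=O | starting material
2 | iodomethane | CI | starting material
3 | lithium dienolate of carvone (not isolated) | CC1=CC[C@@H](C(C)=C)C=C1O[Li] | intermediate
4 | trans-6-methylcarvone (methyl trans to isopropenyl; C6 epimer also usable) | CC1=CC[C@@H](C(C)=C)[C@H](C)C1=O | intermediate
5 | allyl bromide | C=CCBr | starting material
6 | lithium enolate of 6-methylcarvone (not isolated) | CC1=CC[C@@H](C(C)=C)C(C)=C1O[Li] | intermediate
7 | 6-allyl-6-methylcarvone (allyl trans, methyl cis to isopropenyl) | CC1=CC[C@@H](C(C)=C)[C@](C)(CC=C)C1=O | intermediate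
8 | B-alkyldicyclohexylborane of 7 (boron on the allyl terminus; not isolated) | CC1=CC[C@@H](C(C)=C)[C@](C)(CCCB(C2CCCCC2)C2CCCCC2)C1=O | intermediate
9 | 6-(3-hydroxypropyl)-6-methylcarvone (hydroxypropyl trans to isopropenyl) | CC1=CC[C@@H](C(C)=C)[C@](C)(CCCO)C1=O | intermediate
10 | 6-methyl-6-(3-oxopropyl)carvone (oxopropyl trans to isopropenyl) | CC1=CC[C@@H](C(C)=C)[C@](C)(CCC=O)C1=O | intermediate
11 | 3β-hydroxy-11-nordrim-7-en-9-one (trans-decalin, 5α-H, 10β-CH3) | CC1=CC[C@H]2C(C)(C)[C@@H](O)CC[C@]2(C)C1=O | intermediate
12 | 3β-(tert-butyldimethylsilyloxy)-11-nordrim-7-en-9-one | CC1=CC[C@H]2C(C)(C)[C@@H](O[Si](C)(C)C(C)(C)C)CC[C@]2(C)C1=O | intermediate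
13 | 3β-(tert-butyldimethylsilyloxy)-7α,8α-epoxy-11-nordriman-9-one | C[C@@]12O[C@@H]1C[C@H]3C(C)(C)[C@@H](O[Si](C)(C)C(C)(C)C)CC[C@]3(C)C2=O | intermediate
14 | hydrazone of epoxy ketone 13 (not isolated) | C[C@@]12O[C@@H]1C[C@H]3C(C)(C)[C@@H](O[Si](C)(C)C(C)(C)C)CC[C@]3(C)C2=NN | intermediate
15 | 3β-(tert-butyldimethylsilyloxy)-11-nordrim-8-en-7α-ol | CC1=C[C@@]2(C)CC[C@H](O[Si](C)(C)C(C)(C)C)C(C)(C)[C@@H]2C[C@H]1O | intermediate
16 | tributyl(iodomethyl)stannane | IC[Sn](CCCC)(CCCC)CCCC | starting material
17 | potassium 7α-alkoxide of 15 (not isolated) | CC1=C[C@@]2(C)CC[C@H](O[Si](C)(C)C(C)(C)C)C(C)(C)[C@@H]2C[C@H]1O[K] | intermediate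
18 | 3β-(tert-butyldimethylsilyloxy)-7α-[(tributylstannyl)methoxy]-11-nordrim-8-ene | CC1=C[C@@]2(C)CC[C@H](O[Si](C)(C)C(C)(C)C)C(C)(C)[C@@H]2C[C@H]1OC[Sn](CCCC)(CCCC)CCCC | intermediate
19 | 7α-(lithiomethoxy) ether, the α-alkoxymethyllithium (not isolated) | CC1=C[C@@]2(C)CC[C@H](O[Si](C)(C)C(C)(C)C)C(C)(C)[C@@H]2C[C@H]1OC[Li] | intermediate
20 | 3β-(tert-butyldimethylsilyloxy)-9-epi-drim-7-en-11-ol (9β-H, CH2OH on the α face) | CC1=CC[C@H]2C(C)(C)[C@@H](O[Si](C)(C)C(C)(C)C)CC[C@]2(C)[C@@H]1CO | intermediate
21 | isofraxidin (7-hydroxy-6,8-dimethoxycoumarin) | COc1cc2ccc(=O)oc2c(OC)c1O | starting material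
22 | 7-O-[3β-(tert-butyldimethylsilyloxy)-9-epi-drim-7-en-11-yl]isofraxidin | COc1cc2ccc(=O)oc2c(OC)c1OC[C@@H]1C(C)=CC[C@H]2C(C)(C)[C@@H](O[Si](C)(C)C(C)(C)C)CC[C@]12C | intermediate
23 | 7-O-(3β-hydroxy-9-epi-drim-7-en-11-yl)isofraxidin | COc1cc2ccc(=O)oc2c(OC)c1OC[C@@H]1C(C)=CC[C@H]2C(C)(C)[C@@H](O)CC[C@]12C | intermediate
24 | 7-O-(3-oxo-9-epi-drim-7-en-11-yl)isofraxidin, CNP0127079.1 | COc1cc2ccc(=O)oc2c(OC)c1OC[C@@H]1C(C)=CC[C@H]2C(C)(C)C(=O)CC[C@]12C | target

**Count**

Total steps: 13. Longest linear sequence: 13 steps, from 1 to 24.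

**Steps most likely to fail**

Step 5. Hydrogen-atom transfer may go to the enone, the silane may reduce the aldehyde before ring closure, or the cyclized alkoxy radical may reopen by β-scission. The fallback generates the same C4 radical by halogen abstraction. It sets out from 10: Markovnikov addition of HBr (CH2Cl2, −40 °C) to the isopropenyl group should give the tertiary bromide 5-(2-bromopropan-2-yl)-2,6-dimethyl-6-(3-oxopropyl)cyclohex-2-en-1-one F1. Slow addition of Bu3SnH with AIBN (benzene, 80 °C) should then give the C4 radical, 6-exo closure onto the aldehyde and hydrogen transfer from the stannane to the alkoxy radical. The fallback comes back to the route at 11.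

Step 8. Hydrazone formation may be slow at a carbonyl flanked by two fully substituted carbons, and the diazene may decompose along other paths. The fallback is a radical epoxide fragmentation that needs no condensation at C9. It sets out from 13: NaBH4 (MeOH, 0 °C) should give the 7α,8α-epoxy-9-ol F2 (either C9 epimer serves). Thiocarbonyldiimidazole with DMAP (1,2-dichloroethane, reflux) should give its O-(imidazol-1-ylthiocarbonyl) derivative F3. Bu3SnH/AIBN (benzene, 80 °C) should then form the C9 radical, which opens the epoxide at C8–O, and the C7 alkoxy radical takes hydrogen from the stannane. The fallback comes back at 15.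

Step 10. The carbanion may be protonated or undergo a [1,2]-shift before rearranging, and any loss of α-face selectivity in step 7 would be passed on to C9. The fallback takes its stereocontrol from the C10 methyl and erases the C7 centre. It sets out from 15: MnO2 (CH2Cl2) should give 3β-(tert-butyldimethylsilyloxy)-11-nordrim-8-en-7-one F4. Conjugate addition of (i-PrO)Me2SiCH2MgCl with CuBr·SMe2 (THF, −78 → −20 °C) should occur at C9 on the α face, anti to the axial C10 methyl. Trapping the enolate with N-(5-chloro-2-pyridyl)bis(trifluoromethanesulfonimide) (Comins' reagent) should give the 9α-[(isopropoxydimethylsilyl)methyl] C7 enol triflate F5. Reduction with Pd(OAc)2, PPh3, HCO2H and Bu3N (DMF, 60 °C) should give the 9α-[(isopropoxydimethylsilyl)methyl]-7-ene F6. Tamao oxidation (KF, KHCO3, H2O2, THF/MeOH) then comes back to the route at 20.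

**Further compounds**

F1 | step 5 | 5-(2-bromopropan-2-yl)-2,6-dimethyl-6-(3-oxopropyl)cyclohex-2-en-1-one (configuration as in 10) | CC1=CC[C@@H](C(C)(C)Br)[C@](C)(CCC=O)C1=O
F2 | step 8 | 3β-(tert-butyldimethylsilyloxy)-7α,8α-epoxy-11-nordriman-9-ol (C9 epimer not critical) | C[C@@]12O[C@@H]1C[C@H]3C(C)(C)[C@@H](O[Si](C)(C)C(C)(C)C)CC[C@]3(C)C2O
F3 | step 8 | O-(imidazol-1-ylthiocarbonyl) derivative of F2 | C[C@@]12O[C@@H]1C[C@H]3C(C)(C)[C@@H](O[Si](C)(C)C(C)(C)C)CC[C@]3(C)C2OC(=S)n4ccnc4
F4 | step 10 | 3β-(tert-butyldimethylsilyloxy)-11-nordrim-8-en-7-one | CC1=C[C@@]2(C)CC[C@H](O[Si](C)(C)C(C)(C)C)C(C)(C)[C@@H]2CC1=O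
F5 | step 10 | 3β-(tert-butyldimethylsilyloxy)-9α-[(isopropoxydimethylsilyl)methyl]-11-nordrim-7-en-7-yl triflate (9β-H) | CC1=C(OS(=O)(=O)C(F)(F)F)C[C@H]2C(C)(C)[C@@H](O[Si](C)(C)C(C)(C)C)CC[C@]2(C)[C@@H]1C[Si](C)(C)OC(C)C
F6 | step 10 | 3β-(tert-butyldimethylsilyloxy)-9α-[(isopropoxydimethylsilyl)methyl]-11-nordrim-7-ene (9β-H) | CC1=CC[C@H]2C(C)(C)[C@@H](O[Si](C)(C)C(C)(C)C)CC[C@]2(C)[C@@H]1C[Si](C)(C)OC(C)C
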